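**Retrosynthetic overview**

1. The strategy rests on ring B, the cycloheptane C1–C2–C3–C4–C5–C6–C10: the methylidene on C1 lies between ring-fusion C10 and the CH2 C2, so C1(=CH2)–C2–C3 is the retron of a carbonyl-ene reaction. Cutting C2–C3 gives the cis-cyclopentane aldehyde 15 (C10 isopropenyl, C6–CMe2–CH2–CHO); the C3 hydroxyl is removed afterwards.
2. Ring A (cyclopentane C6–C10) comes first: C9 by asymmetric methylation of keto ester 1, C10–C1 by Stille acetylation of an enol triflate, C6–C5 by conjugate reverse prenylation of enone 8.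
3. The 2,7-dioxabicyclo[3.2.1]octan-3-one (C11–C16) is built last: C11–C15 by 5-exo radical cyclization of a bromoacetal from enol ether 21 and (R)-hydroxyglutaconate 27, then O–C12 acylal lactonization, then C14–O by enolate oxidation.
4. Order of ring formation: cyclopentane (from 1), cycloheptane (step 11), oxolane (step 22), δ-lactone (step 24).

Key step: step 11

Remark (numbering): C1(=CH2)–C2–C3–C4–C5(Me2)–C6–C10 is the seven-membered ring, C6–C7–C8–C9(Me)–C10 the five-membered ring; C11 is the CH on C9, C12 the acetal CH, C13 the lactone C=O, C14 the CH–OAc, C15 the bridgehead CH, C16 the CH–CO2Me.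
Remark (step 1): the antipode of the ammonium catalyst is taken to be the one that gives the (R)-ester 2.
Remark (mixtures): the carbinol C3 in 16 and 17, the bromide carbon C11 in 28 and the acetal carbon C12 in 28–30 are carried as epimer mixtures; none of these centres survives as such.

**Route**

Step 1
Reactants: 1 tert-butyl 2-oxocyclopentane-1-carboxylate
Product: 2 tert-butyl (1R)-1-methyl-2-oxocyclopentane-1-carboxylate
Conditions: MeI, K2CO3, (11bS,11'bS)-2,2',6,6'-tetrakis(3,4,5-trifluorophenyl)-3,3',5,5'-tetrahydro-4,4'-spirobi[dinaphtho[2,1-c:1',2'-e]azepin]-4-ium bromide (1 mol %), toluene, −20 °C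
Reagents that add atoms: iodomethane CI
Why: Asymmetric phase-transfer alkylation of the β-keto ester enolate, in which the chiral ammonium ion shields one enolate face so that methylation sets the quaternary C9 centre.

Step 2
Reactants: 2 tert-butyl (1R)-1-methyl-2-oxocyclopentane-1-carboxylate
Product: 3 (2S)-2-(hydroxymethyl)-2-methylcyclopentan-1-ol (both C1 epimers)
Conditions: LiAlH4, THF, 0 °C to reflux
Reagents that add atoms: none
Why: Hydride reduction of ketone and tert-butyl ester to the 1,3-diol; the carbinol configuration is irrelevant because step 4 reoxidises it.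

Step 3
Reactants: 3 (2S)-2-(hydroxymethyl)-2-methylcyclopentan-1-ol
Product: 4 (2S)-2-methyl-2-(triisopropylsilyloxymethyl)cyclopentan-1-ol
Conditions: i-Pr3SiCl, imidazole, DMF, 0 °C to rt
Reagents that add atoms: chlorotri(propan-2-yl)silane CC(C)[Si](Cl)(C(C)C)C(C)C
Why: Silylation with a bulky silyl chloride should be selective for the primary hydroxyl over the secondary one next to the quaternary carbon.

Step 4
Reactants: 4 (2S)-2-methyl-2-(triisopropylsilyloxymethyl)cyclopentan-1-ol
Product: 5 (2S)-2-methyl-2-(triisopropylsilyloxymethyl)cyclopentan-1-one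
Conditions: Dess–Martin periodinane, NaHCO3, CH2Cl2, rt
Reagents that add atoms: none
Why: Dess–Martin oxidation of the secondary alcohol leaves the silyl ether intact, and C9 has no α-hydrogen to epimerise.

Step 5
Reactants: 5 (2S)-2-methyl-2-(triisopropylsilyloxymethyl)cyclopentan-1-one
Product: 6 (5S)-5-methyl-5-(triisopropylsilyloxymethyl)cyclopent-1-en-1-yl trifluoromethanesulfonate
Conditions: KN(SiMe3)2, THF, −78 °C; PhNTf2, −78 °C to rt
Reagents that add atoms: N-phenylbis(trifluoromethanesulfonimide) O=S(=O)(N(c1ccccc1)S(=O)(=O)C(F)(F)F)C(F)(F)F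
Why: Enolisation can occur only toward C6 because C9 is quaternary, and O-sulfonylation of the potassium enolate gives the C10 enol triflate.

Step 6
Reactants: 6 (5S)-5-methyl-5-(triisopropylsilyloxymethyl)cyclopent-1-en-1-yl trifluoromethanesulfonate
Product: 8 1-[(5R)-5-methyl-5-(triisopropylsilyloxymethyl)cyclopent-1-en-1-yl]ethan-1-one, via ethoxydiene 7 (not isolated)
Conditions: tributyl(1-ethoxyethenyl)stannane, Pd(PPh3)4 (5 mol %), LiCl, THF, 65 °C; then 1 M HCl, rt
Reagents that add atoms: tributyl(1-ethoxyethenyl)stannane C=C(OCC)[Sn](CCCC)(CCCC)CCCC; water O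
Why: Stille coupling of the enol triflate with an α-alkoxyvinyl stannane (acetyl anion equivalent, well precedented on enol triflates next to quaternary carbons) forms C10–C1, and hydrolysis of the enol ether gives the conjugated methyl ketone.

Step 7
Reactants: 8 1-[(5R)-5-methyl-5-(triisopropylsilyloxymethyl)cyclopent-1-en-1-yl]ethan-1-one; 9 trimethyl(3-methylbut-2-en-1-yl)silane
Product: 11 1-[(1R,2R,5R)-2-methyl-5-(2-methylbut-3-en-2-yl)-2-(triisopropylsilyloxymethyl)cyclopentyl]ethan-1-one, via titanium enolate 10 (not isolated)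
Conditions: TiCl4, CH2Cl2, −78 °C; MeOH then aq. NaHCO3 at −78 °C
Reagents that add atoms: none
Why: Hosomi–Sakurai conjugate addition in which the allylsilane attacks C6 through its γ-carbon (forming C6–C5 and the quaternary C5) on the face anti to the bulky silyloxymethyl group on C9, after which the titanium enolate should be protonated at C10 from the face opposite to the new tert-alkyl group, giving the all-cis ketone under kinetic control.

Step 8
Reactants: 11 1-[(1R,2R,5R)-2-methyl-5-(2-methylbut-3-en-2-yl)-2-(triisopropylsilyloxymethyl)cyclopentyl]ethan-1-one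
Product: 12 {[(1R,2S,3R)-1-methyl-3-(2-methylbut-3-en-2-yl)-2-(prop-1-en-2-yl)cyclopentyl]methoxy}tri(propan-2-yl)silane
Conditions: Zn, CH2Br2, TiCl4, THF/CH2Cl2, 0 °C to rt
Reagents that add atoms: dibromomethane BrCBr
Why: Takai–Lombardo methylenation converts the hindered, epimerisable methyl ketone into the isopropenyl group under non-basic conditions, so the kinetic C10 configuration should be kept.

Step 9
Reactants: 12 {[(1R,2S,3R)-1-methyl-3-(2-methylbut-3-en-2-yl)-2-(prop-1-en-2-yl)cyclopentyl]methoxy}tri(propan-2-yl)silane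
Product: 14 3-methyl-3-[(1R,2S,3R)-3-methyl-2-(prop-1-en-2-yl)-3-(triisopropylsilyloxymethyl)cyclopentyl]butan-1-ol, via catechol boronate 13 (not isolated)
Conditions: catecholborane, RhCl(PPh3)3 (2 mol %), THF, 0 °C to rt; then NaOH, H2O2
Reagents that add atoms: hydrogen peroxide OO
Why: Rhodium-catalysed hydroboration strongly prefers the monosubstituted vinyl group over the flanked 1,1-disubstituted isopropenyl group and places boron on the terminal carbon, and oxidation gives the primary alcohol.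

Step 10
Reactants: 14 3-methyl-3-[(1R,2S,3R)-3-methyl-2-(prop-1-en-2-yl)-3-(triisopropylsilyloxymethyl)cyclopentyl]butan-1-ol
Product: 15 3-methyl-3-[(1R,2S,3R)-3-methyl-2-(prop-1-en-2-yl)-3-(triisopropylsilyloxymethyl)cyclopentyl]butanal
Conditions: Dess–Martin periodinane, NaHCO3, CH2Cl2, rt
Reagents that add atoms: none
Why: Buffered Dess–Martin oxidation gives the C3 aldehyde without acid or base that could move the isopropenyl double bond.

Step 11
Reactants: 15 3-methyl-3-[(1R,2S,3R)-3-methyl-2-(prop-1-en-2-yl)-3-(triisopropylsilyloxymethyl)cyclopentyl]butanal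
Product: 16 (1R,3aR,6R,8aS)-1,4,4-trimethyl-8-methylidene-1-(triisopropylsilyloxymethyl)decahydroazulen-6-ol (C3 carbinol drawn as one epimer)
Conditions: Me2AlCl (2 equiv), CH2Cl2, −78 to 0 °C; aq. potassium sodium tartrate
Reagents that add atoms: none
Why: Me2AlCl binds the aldehyde oxygen, the terminal CH2 of the C10 isopropenyl group (C2) attacks the activated C3 while a hydrogen of the isopropenyl methyl passes to oxygen through an asynchronous six-centre ene transition state, and the aluminium alkoxide formed loses methane. The closest known reaction type is the type 2 intramolecular carbonyl-ene cyclization of 6-methylhept-6-enal-type aldehydes with alkylaluminium chlorides, which gives 3-methylidenecycloheptanols. The seven-membered ring C1–C2–C3–C4–C5–C6–C10 is closed in the type 2 mode, that is with the enophile tethered to the central ene carbon C1, by forming C2–C3, and this mode leaves the methylidene exocyclic on C1. The only new stereocentre, C3, follows from the chair-like folding of the forming ring with the aluminium-bound oxygen pseudoequatorial, but either epimer serves because the oxygen is removed in step 13. The step needs the ene pathway in preference to chloride capture at C1, to proton loss from C2 or C10 and to alkene migration: the cis arrangement of the two arms on the cyclopentane and the gem-dimethyl group at C5 hold the reacting ends together, the freely rotating methyl offers the most accessible hydrogen for the six-membered transfer, and Me2AlCl consumes any free proton as methane.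

Step 12
Reactants: 16 (1R,3aR,6R,8aS)-1,4,4-trimethyl-8-methylidene-1-(triisopropylsilyloxymethyl)decahydroazulen-6-ol
Product: 17 O-[(1R,3aR,6R,8aS)-1,4,4-trimethyl-8-methylidene-1-(triisopropylsilyloxymethyl)decahydroazulen-6-yl] S-methyl carbonodithioate
Conditions: NaH, imidazole (cat.), THF, 0 °C; CS2; MeI
Reagents that add atoms: carbon disulfide S=C=S; iodomethane CI
Why: Xanthate formation from the secondary alkoxide is the activation stage of the Barton–McCombie deoxygenation.

Step 13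
Reactants: 17 O-[(1R,3aR,6R,8aS)-1,4,4-trimethyl-8-methylidene-1-(triisopropylsilyloxymethyl)decahydroazulen-6-yl] S-methyl carbonodithioate
Product: 18 {[(1R,3aR,8aS)-1,4,4-trimethyl-8-methylidenedecahydroazulen-1-yl]methoxy}tri(propan-2-yl)silane
Conditions: Bu3SnH, AIBN, toluene, 100 °C
Reagents that add atoms: none
Why: Barton–McCombie deoxygenation: the stannyl radical adds to the thiocarbonyl, β-scission gives the secondary C3 radical, and Bu3SnH should reduce it faster than it can add 3-exo to the C1 methylidene.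

Step 14
Reactants: 18 {[(1R,3aR,8aS)-1,4,4-trimethyl-8-methylidenedecahydroazulen-1-yl]methoxy}tri(propan-2-yl)silane
Product: 19 [(1R,3aR,8aS)-1,4,4-trimethyl-8-methylidenedecahydroazulen-1-yl]methanol
Conditions: Bu4NF, THF, rt to 50 °C
Reagents that add atoms: none
Why: Fluoride cleavage of the silyl ether frees the neopentyl alcohol on C9.

Step 15
Reactants: 19 [(1R,3aR,8aS)-1,4,4-trimethyl-8-methylidenedecahydroazulen-1-yl]methanol
Product: 20 (1R,3aR,8aS)-1,4,4-trimethyl-8-methylidenedecahydroazulene-1-carbaldehyde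
Conditions: Dess–Martin periodinane, NaHCO3, CH2Cl2, rt
Reagents that add atoms: none
Why: Dess–Martin oxidation gives the C11 aldehyde, which has no α-hydrogen and cannot epimerise.

Step 16
Reactants: 20 (1R,3aR,8aS)-1,4,4-trimethyl-8-methylidenedecahydroazulene-1-carbaldehyde
Product: 21 (1R,3aR,8aS)-1-(2-methoxyethenyl)-1,4,4-trimethyl-8-methylidenedecahydroazulene (E/Z mixture)
Conditions: MeOCH2PPh3Cl, KN(SiMe3)2, THF, 0 °C to rt
Reagents that add atoms: (methoxymethyl)triphenylphosphonium chloride COC[P+](c1ccccc1)(c1ccccc1)c1ccccc1.[Cl-]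
Why: Wittig methoxymethylenation adds C12 as an enol ether; the alkene geometry is irrelevant because both carbons become sp3 in step 21.

Step 17
Reactants: 22 (4S)-2,2-dimethyl-1,3-dioxolane-4-carbaldehyde; 23 prop-2-en-1-yl 2-(diethoxyphosphoryl)acetate
Product: 24 prop-2-en-1-yl (2E)-3-[(4R)-2,2-dimethyl-1,3-dioxolan-4-yl]prop-2-enoate
Conditions: LiCl, DBU, MeCN, 0 °C to rt
Reagents that add atoms: none
Why: Horner–Wadsworth–Emmons olefination under the mild Masamune–Roush conditions gives the (E)-enoate without epimerising the α-alkoxy aldehyde.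

Step 18
Reactants: 24 prop-2-en-1-yl (2E)-3-[(4R)-2,2-dimethyl-1,3-dioxolan-4-yl]prop-2-enoate
Product: 25 prop-2-en-1-yl (2E,4R)-4,5-dihydroxypent-2-enoate
Conditions: AcOH/H2O 4:1, 40 °C
Reagents that add atoms: none
Why: Acid hydrolysis of the acetonide frees the diol; the (E)-geometry keeps the hydroxyls from lactonising onto the ester.

Step 19
Reactants: 25 prop-2-en-1-yl (2E,4R)-4,5-dihydroxypent-2-enoate
Product: 26 (2R,3E)-2-hydroxy-5-oxo-5-(prop-2-en-1-yloxy)pent-3-enoic acid
Conditions: TEMPO (20 mol %), PhI(OAc)2, MeCN/H2O, 0 °C to rt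
Reagents that add atoms: water O
Why: Oxoammonium oxidation is selective for the primary alcohol and carries it to the carboxylic acid in aqueous medium, leaving the secondary carbinol C16 untouched.

Step 20
Reactants: 26 (2R,3E)-2-hydroxy-5-oxo-5-(prop-2-en-1-yloxy)pent-3-enoic acid
Product: 27 1-methyl 5-(prop-2-en-1-yl) (2R,3E)-2-hydroxypent-3-enedioate
Conditions: Me3SiCHN2, MeOH/toluene, 0 °C
Reagents that add atoms: (trimethylsilyl)diazomethane C[Si](C)(C)C=[N+]=[N-]
Why: Diazoalkane esterification gives the methyl ester under neutral conditions that do not touch the allyl ester or the stereocentre.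

Step 21
Reactants: 21 (1R,3aR,8aS)-1-(2-methoxyethenyl)-1,4,4-trimethyl-8-methylidenedecahydroazulene; 27 1-methyl 5-(prop-2-en-1-yl) (2R,3E)-2-hydroxypent-3-enedioate
Product: 28 1-methyl 5-(prop-2-en-1-yl) (2R,3E)-2-{2-bromo-1-methoxy-2-[(1R,3aR,8aS)-1,4,4-trimethyl-8-methylidenedecahydroazulen-1-yl]ethoxy}pent-3-enedioate (epimers at C11 and C12)
Conditions: NBS, CH2Cl2, −40 to 0 °C
Reagents that add atoms: N-bromosuccinimide O=C1CCC(=O)N1Br
Why: Bromoacetalization: the electron-rich enol ether is brominated at C11 much faster than the C1 methylidene, and the oxocarbenium ion at C12 is captured by the hydroxyl of 27.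

Step 22
Reactants: 28 1-methyl 5-(prop-2-en-1-yl) (2R,3E)-2-{2-bromo-1-methoxy-2-[(1R,3aR,8aS)-1,4,4-trimethyl-8-methylidenedecahydroazulen-1-yl]ethoxy}pent-3-enedioate
Product: 29 methyl (2R,3R,4R)-5-methoxy-3-[2-oxo-2-(prop-2-en-1-yloxy)ethyl]-4-[(1R,3aR,8aS)-1,4,4-trimethyl-8-methylidenedecahydroazulen-1-yl]oxolane-2-carboxylate (C12 epimers)
Conditions: Bu3SnH (slow addition), AIBN, benzene, 80 °C
Reagents that add atoms: none
Why: Ueno–Stork 5-exo-trig radical cyclization in which the C11 radical adds to C15, the β-carbon of the enoate; in the chair-like transition state (Beckwith rules) the C9 substituent on the radical carbon and the C16 ester both sit pseudoequatorial, which should give the 1,5-cis (C11/C15) and 4,5-trans (C15/C16) relationships of the target from the fixed C16 centre of 27.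

Step 23
Reactants: 29 methyl (2R,3R,4R)-5-methoxy-3-[2-oxo-2-(prop-2-en-1-yloxy)ethyl]-4-[(1R,3aR,8aS)-1,4,4-trimethyl-8-methylidenedecahydroazulen-1-yl]oxolane-2-carboxylate
Product: 30 2-[(2R,3R,4R)-5-methoxy-2-(methoxycarbonyl)-4-[(1R,3aR,8aS)-1,4,4-trimethyl-8-methylidenedecahydroazulen-1-yl]oxolan-3-yl]acetic acid
Conditions: Pd(PPh3)4 (5 mol %), morpholine, THF, rt
Reagents that add atoms: none
Why: Tsuji–Trost deallylation through a π-allylpalladium intermediate frees the C13 acid under neutral conditions that spare the methyl ester, the acetal and the acid-sensitive methylidene.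

Step 24
Reactants: 30 2-[(2R,3R,4R)-5-methoxy-2-(methoxycarbonyl)-4-[(1R,3aR,8aS)-1,4,4-trimethyl-8-methylidenedecahydroazulen-1-yl]oxolan-3-yl]acetic acid
Product: 31 methyl (1S,5R,6R,8R)-3-oxo-8-[(1R,3aR,8aS)-1,4,4-trimethyl-8-methylidenedecahydroazulen-1-yl]-2,7-dioxabicyclo[3.2.1]octane-6-carboxylate
Conditions: PPTS (20 mol %), 5 Å molecular sieves, CH2Cl2, 40 °C
Reagents that add atoms: none
Why: Acid-catalysed acetal exchange (acylal lactonization): loss of methanol gives the C12 oxocarbenium ion, which the carboxyl on C15 can reach only from its own face, so the six-membered lactone closes and the bridge fixes C12 whatever its configuration in 30.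

Step 25
Reactants: 31 methyl (1S,5R,6R,8R)-3-oxo-8-[(1R,3aR,8aS)-1,4,4-trimethyl-8-methylidenedecahydroazulen-1-yl]-2,7-dioxabicyclo[3.2.1]octane-6-carboxylate
Product: 32 methyl (1S,4S,5S,6R,8R)-4-hydroxy-3-oxo-8-[(1R,3aR,8aS)-1,4,4-trimethyl-8-methylidenedecahydroazulen-1-yl]-2,7-dioxabicyclo[3.2.1]octane-6-carboxylate
Conditions: KN(SiMe3)2, THF, −78 °C; 3-phenyl-2-(phenylsulfonyl)oxaziridine, −78 °C; AcOH
Reagents that add atoms: 3-phenyl-2-(phenylsulfonyl)oxaziridine O=S(=O)(c1ccccc1)N1OC1c1ccccc1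
Why: Enolate hydroxylation with a Davis oxaziridine: the accessible C14 methylene is deprotonated in preference to the concave C16–H, and the oxidant should approach C14 on the face away from the C9 substituent that sits axially over the lactone, giving the equatorial hydroxyl.

Step 26
Reactants: 32 methyl (1S,4S,5S,6R,8R)-4-hydroxy-3-oxo-8-[(1R,3aR,8aS)-1,4,4-trimethyl-8-methylidenedecahydroazulen-1-yl]-2,7-dioxabicyclo[3.2.1]octane-6-carboxylate
Product: 33 methyl (1S,4S,5R,6R,8R)-4-(acetyloxy)-3-oxo-8-[(1R,3aR,8aS)-1,4,4-trimethyl-8-methylidenedecahydroazulen-1-yl]-2,7-dioxabicyclo[3.2.1]octane-6-carboxylate (CNP0215240.1)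
Conditions: Ac2O, pyridine, DMAP (cat.), CH2Cl2, 0 °C
Reagents that add atoms: acetic anhydride CC(=O)OC(C)=O
Why: DMAP-catalysed acetylation of the secondary alcohol with retention at C14 completes the target.

**Compound list**

1 | tert-butyl 2-oxocyclopentane-1-carboxylate | O=C1CCCC1C(=O)OC(C)(C)C | starting material
2 | tert-butyl (1R)-1-methyl-2-oxocyclopentane-1-carboxylate | O=C1[C@](C)(C(=O)OC(C)(C)C)CCC1 | intermediate
3 | (2S)-2-(hydroxymethyl)-2-methylcyclopentan-1-ol (C1 epimers) | OC1[C@](C)(CO)CCC1 | intermediate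
4 | (2S)-2-methyl-2-({[tri(propan-2-yl)silyl]oxy}methyl)cyclopentan-1-ol (C1 epimers) | OC1[C@](C)(CO[Si](C(C)C)(C(C)C)C(C)C)CCC1 | intermediate
5 | (2S)-2-methyl-2-({[tri(propan-2-yl)silyl]oxy}methyl)cyclopentan-1-one | O=C1[C@](C)(CO[Si](C(C)C)(C(C)C)C(C)C)CCC1 | intermediate
6 | (5S)-5-methyl-5-({[tri(propan-2-yl)silyl]oxy}methyl)cyclopent-1-en-1-yl trifluoromethanesulfonate | O=S(=O)(OC1=CCC[C@@]1(C)CO[Si](C(C)C)(C(C)C)C(C)C)C(F)(F)F | intermediate
7 | {[(1R)-2-(1-ethoxyethenyl)-1-methylcyclopent-2-en-1-yl]methoxy}tri(propan-2-yl)silane | CCOC(=C)C1=CCC[C@@]1(C)CO[Si](C(C)C)(C(C)C)C(C)C | intermediate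
8 | 1-[(5R)-5-methyl-5-({[tri(propan-2-yl)silyl]oxy}methyl)cyclopent-1-en-1-yl]ethan-1-one | CC(=O)C1=CCC[C@@]1(C)CO[Si](C(C)C)(C(C)C)C(C)C | intermediate
9 | trimethyl(3-methylbut-2-en-1-yl)silane | CC(C)=CC[Si](C)(C)C | starting material
10 | trichlorotitanium enolate of 11 (C10=C1 enolate, C6 configured as in 11) | CC(O[Ti](Cl)(Cl)Cl)=C1[C@](C)(CO[Si](C(C)C)(C(C)C)C(C)C)CC[C@H]1C(C)(C)C=C | intermediate
11 | 1-[(1R,2R,5R)-2-methyl-5-(2-methylbut-3-en-2-yl)-2-({[tri(propan-2-yl)silyl]oxy}methyl)cyclopentyl]ethan-1-one | CC(=O)[C@H]1[C@](C)(CO[Si](C(C)C)(C(C)C)C(C)C)CC[C@H]1C(C)(C)C=C | intermediate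
12 | {[(1R,2S,3R)-1-methyl-3-(2-methylbut-3-en-2-yl)-2-(prop-1-en-2-yl)cyclopentyl]methoxy}tri(propan-2-yl)silane | CC(=C)[C@H]1[C@](C)(CO[Si](C(C)C)(C(C)C)C(C)C)CC[C@H]1C(C)(C)C=C | intermediate
13 | 2-{3-methyl-3-[(1R,2S,3R)-3-methyl-2-(prop-1-en-2-yl)-3-({[tri(propan-2-yl)silyl]oxy}methyl)cyclopentyl]butyl}-1,3,2-benzodioxaborole | CC(=C)[C@H]1[C@](C)(CO[Si](C(C)C)(C(C)C)C(C)C)CC[C@H]1C(C)(C)CCB2Oc3ccccc3O2 | intermediate
14 | 3-methyl-3-[(1R,2S,3R)-3-methyl-2-(prop-1-en-2-yl)-3-({[tri(propan-2-yl)silyl]oxy}methyl)cyclopentyl]butan-1-ol | CC(=C)[C@H]1[C@](C)(CO[Si](C(C)C)(C(C)C)C(C)C)CC[C@H]1C(C)(C)CCO | intermediate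
15 | 3-methyl-3-[(1R,2S,3R)-3-methyl-2-(prop-1-en-2-yl)-3-({[tri(propan-2-yl)silyl]oxy}methyl)cyclopentyl]butanal | CC(=C)[C@H]1[C@](C)(CO[Si](C(C)C)(C(C)C)C(C)C)CC[C@H]1C(C)(C)CC=O | intermediate
16 | (1R,3aR,6R,8aS)-1,4,4-trimethyl-8-methylidene-1-({[tri(propan-2-yl)silyl]oxy}methyl)decahydroazulen-6-ol (cis-fused; the 6-epimer serves equally) | C=C1C[C@H](O)CC(C)(C)[C@@H]2CC[C@@](C)(CO[Si](C(C)C)(C(C)C)C(C)C)[C@H]12 | intermediate
17 | O-[(1R,3aR,6R,8aS)-1,4,4-trimethyl-8-methylidene-1-({[tri(propan-2-yl)silyl]oxy}methyl)decahydroazulen-6-yl] S-methyl carbonodithioate | C=C1C[C@H](OC(=S)SC)CC(C)(C)[C@@H]2CC[C@@](C)(CO[Si](C(C)C)(C(C)C)C(C)C)[C@H]12 | intermediate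
18 | {[(1R,3aR,8aS)-1,4,4-trimethyl-8-methylidenedecahydroazulen-1-yl]methoxy}tri(propan-2-yl)silane | C=C1CCCC(C)(C)[C@@H]2CC[C@@](C)(CO[Si](C(C)C)(C(C)C)C(C)C)[C@H]12 | intermediate
19 | [(1R,3aR,8aS)-1,4,4-trimethyl-8-methylidenedecahydroazulen-1-yl]methanol | C=C1CCCC(C)(C)[C@@H]2CC[C@@](C)(CO)[C@H]12 | intermediate
20 | (1R,3aR,8aS)-1,4,4-trimethyl-8-methylidenedecahydroazulene-1-carbaldehyde | C=C1CCCC(C)(C)[C@@H]2CC[C@@](C)(C=O)[C@H]12 | intermediate
21 | (1R,3aR,8aS)-1-(2-methoxyethenyl)-1,4,4-trimethyl-8-methylidenedecahydroazulene (E/Z) | C=C1CCCC(C)(C)[C@@H]2CC[C@@](C)(C=COC)[C@H]12 | intermediate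
22 | (4S)-2,2-dimethyl-1,3-dioxolane-4-carbaldehyde | O=C[C@@H]1COC(C)(C)O1 | starting material
23 | prop-2-en-1-yl 2-(diethoxyphosphoryl)acetate | CCOP(=O)(CC(=O)OCC=C)OCC | starting material
24 | prop-2-en-1-yl (2E)-3-[(4R)-2,2-dimethyl-1,3-dioxolan-4-yl]prop-2-enoate | C=CCOC(=O)/C=C/[C@@H]1COC(C)(C)O1 | intermediate
25 | prop-2-en-1-yl (2E,4R)-4,5-dihydroxypent-2-enoate | C=CCOC(=O)/C=C/[C@@H](O)CO | intermediate
26 | (2R,3E)-2-hydroxy-5-oxo-5-(prop-2-en-1-yloxy)pent-3-enoic acid | C=CCOC(=O)/C=C/[C@@H](O)C(=O)O | intermediate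
27 | 1-methyl 5-(prop-2-en-1-yl) (2R,3E)-2-hydroxypent-3-enedioate | C=CCOC(=O)/C=C/[C@@H](O)C(=O)OC | intermediate
28 | 1-methyl 5-(prop-2-en-1-yl) (2R,3E)-2-{2-bromo-1-methoxy-2-[(1R,3aR,8aS)-1,4,4-trimethyl-8-methylidenedecahydroazulen-1-yl]ethoxy}pent-3-enedioate (C11, C12 epimers) | C=C1CCCC(C)(C)[C@@H]2CC[C@@](C)(C(Br)C(OC)O[C@H](/C=C/C(=O)OCC=C)C(=O)OC)[C@H]12 | intermediate
29 | methyl (2R,3R,4R)-5-methoxy-3-[2-oxo-2-(prop-2-en-1-yloxy)ethyl]-4-[(1R,3aR,8aS)-1,4,4-trimethyl-8-methylidenedecahydroazulen-1-yl]oxolane-2-carboxylate (C5 epimers) | C=C1CCCC(C)(C)[C@@H]2CC[C@@](C)([C@@H]3C(OC)O[C@@H](C(=O)OC)[C@@H]3CC(=O)OCC=C)[C@H]12 | intermediate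
30 | 2-[(2R,3R,4R)-5-methoxy-2-(methoxycarbonyl)-4-[(1R,3aR,8aS)-1,4,4-trimethyl-8-methylidenedecahydroazulen-1-yl]oxolan-3-yl]acetic acid (C5 epimers) | C=C1CCCC(C)(C)[C@@H]2CC[C@@](C)([C@@H]3C(OC)O[C@@H](C(=O)OC)[C@@H]3CC(=O)O)[C@H]12 | intermediate
31 | methyl (1S,5R,6R,8R)-3-oxo-8-[(1R,3aR,8aS)-1,4,4-trimethyl-8-methylidenedecahydroazulen-1-yl]-2,7-dioxabicyclo[3.2.1]octane-6-carboxylate | C=C1CCCC(C)(C)[C@@H]2CC[C@@](C)([C@@H]3[C@@H]4OC(=O)C[C@H]3[C@H](C(=O)OC)O4)[C@H]12 | intermediate
32 | methyl (1S,4S,5S,6R,8R)-4-hydroxy-3-oxo-8-[(1R,3aR,8aS)-1,4,4-trimethyl-8-methylidenedecahydroazulen-1-yl]-2,7-dioxabicyclo[3.2.1]octane-6-carboxylate | C=C1CCCC(C)(C)[C@@H]2CC[C@@](C)([C@@H]3[C@@H]4OC(=O)[C@@H](O)[C@H]3[C@H](C(=O)OC)O4)[C@H]12 | intermediate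
33 | methyl (1S,4S,5R,6R,8R)-4-(acetyloxy)-3-oxo-8-[(1R,3aR,8aS)-1,4,4-trimethyl-8-methylidenedecahydroazulen-1-yl]-2,7-dioxabicyclo[3.2.1]octane-6-carboxylate | C=C1CCCC(C)(C)[C@@H]2CC[C@@](C)([C@@H]3[C@@H]4OC(=O)[C@@H](OC(C)=O)[C@H]3[C@H](C(=O)OC)O4)[C@H]12 | target

**Step count**

Total: 26 steps. Longest linear sequence: 22 steps (steps 1–16 and 21–26); steps 17–20 prepare the side component 27.

**Steps most likely to fail**

Step 7 (conjugate addition). The control of C6 by the remote C9 centre is only a 1,3-steric effect: the silane may add on the face of the silyloxymethyl group, and the kinetic C10 centre may be lost by enolisation during the Lewis-acidic quench. The fallback replaces steric control by hydrogen delivery directed by the C9 hydroxymethyl group. It sets out from 11, whatever its C6/C10 composition, and returns at 14.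
- Hydroboration of the vinyl group (catecholborane, RhCl(PPh3)3; then NaOH, H2O2) should give the hydroxy ketone F1.
- Acylation with pivaloyl chloride and pyridine should give the pivalate F2.
- Dehydrogenation with IBX in DMSO at 70 °C should give the tetrasubstituted enone F3, in which both doubtful centres are erased.
- Bu4NF should give the hydroxy enone F4.
- H2 with [Ir(cod)(PCy3)(py)]PF6 in CH2Cl2 should add both hydrogens to C6 and C10 from the face of the coordinating hydroxyl, giving the all-cis hydroxy ketone F5.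
- Silylation (i-Pr3SiOTf, 2,6-lutidine) should give the silyl ether F6, and methylenation as in step 8 the isopropenyl pivalate F7.
- i-Bu2AlH removes the pivalate and gives 14.

Step 11 (ene closure). The cationic pathway may be diverted to chloride capture at C1, to proton loss into the ring (endocyclic alkene), or to intermolecular reaction of the aldehyde before the seven-membered ring closes. The fallback forms the same C2–C3 bond by an organochromium allylation. It sets out from 15 and returns at 16.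
- Ene-type allylic chlorination of the isopropenyl methyl (Ca(OCl)2, CO2, CH2Cl2/H2O, 0 °C) should give the allylic chloride F8.
- CrCl2 in THF at high dilution (Nozaki–Hiyama allylation) should generate the allylchromium species, which adds to the aldehyde through its γ-carbon C2 with transposition of the double bond onto C1, giving 16.

Step 22 (radical cyclization). The very bulky C9 substituent on the radical carbon may leave the pseudoequatorial position to avoid the vicinal C14 carbon, so that C11 forms with the wrong configuration relative to C15. The fallback cyclises onto an alkyne and then sets C15 by hydride delivery. It sets out from 21 and 22 and returns at 29.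
- Aldehyde 22 with dimethyl (1-diazo-2-oxopropyl)phosphonate and K2CO3 in MeOH (Ohira–Bestmann) should give the alkyne F9.
- n-BuLi and allyl chloroformate should give the ynoate F10.
- AcOH/H2O should give the diol F11, TEMPO/PhI(OAc)2 the acid F12, and Me3SiCHN2 the hydroxy ynoate F13.
- NBS should join 21 and F13 to the bromoacetal F14.
- Bu3SnH/AIBN should give, by 5-exo-dig closure, the alkylidene oxolane F15. Here only the 1,3-relation of C11 to C16 has to be controlled (both substituents pseudoequatorial, no vicinal clash with the sp carbon).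
- Conjugate reduction with [(Ph3P)CuH]6 should deliver hydride to C15 on the face opposite to the adjacent C9 substituent and give 29.

**Further compounds**

F1 | step 7 | 1-[(2R)-5-(4-hydroxy-2-methylbutan-2-yl)-2-methyl-2-({[tri(propan-2-yl)silyl]oxy}methyl)cyclopentyl]ethan-1-one (C6/C10 isomer mixture) | CC(=O)C1[C@](C)(CO[Si](C(C)C)(C(C)C)C(C)C)CCC1C(C)(C)CCO
F2 | step 7 | pivalate of F1 | CC(=O)C1[C@](C)(CO[Si](C(C)C)(C(C)C)C(C)C)CCC1C(C)(C)CCOC(=O)C(C)(C)C
F3 | step 7 | 3-[(3R)-2-acetyl-3-methyl-3-({[tri(propan-2-yl)silyl]oxy}methyl)cyclopent-1-en-1-yl]-3-methylbutyl 2,2-dimethylpropanoate | CC(=O)C1=C(C(C)(C)CCOC(=O)C(C)(C)C)CC[C@@]1(C)CO[Si](C(C)C)(C(C)C)C(C)C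
F4 | step 7 | 3-[(3R)-2-acetyl-3-(hydroxymethyl)-3-methylcyclopent-1-en-1-yl]-3-methylbutyl 2,2-dimethylpropanoate | CC(=O)C1=C(C(C)(C)CCOC(=O)C(C)(C)C)CC[C@@]1(C)CO
F5 | step 7 | all-cis 3-[2-acetyl-3-(hydroxymethyl)-3-methylcyclopentyl]-3-methylbutyl 2,2-dimethylpropanoate (acetyl, side chain and C9 methyl on one face) | CC(=O)[C@H]1[C@](C)(CO)CC[C@H]1C(C)(C)CCOC(=O)C(C)(C)C
F6 | step 7 | triisopropylsilyl ether of F5 | CC(=O)[C@H]1[C@](C)(CO[Si](C(C)C)(C(C)C)C(C)C)CC[C@H]1C(C)(C)CCOC(=O)C(C)(C)C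
F7 | step 7 | pivalate of 14 | CC(=C)[C@H]1[C@](C)(CO[Si](C(C)C)(C(C)C)C(C)C)CC[C@H]1C(C)(C)CCOC(=O)C(C)(C)C
F8 | step 11 | 3-[2-(3-chloroprop-1-en-2-yl)-3-methyl-3-({[tri(propan-2-yl)silyl]oxy}methyl)cyclopentyl]-3-methylbutanal (ring configured as in 15) | ClCC(=C)[C@H]1[C@](C)(CO[Si](C(C)C)(C(C)C)C(C)C)CC[C@H]1C(C)(C)CC=O
F9 | step 22 | (4R)-4-ethynyl-2,2-dimethyl-1,3-dioxolane | C#C[C@@H]1COC(C)(C)O1
F10 | step 22 | prop-2-en-1-yl 3-[(4R)-2,2-dimethyl-1,3-dioxolan-4-yl]prop-2-ynoate | C=CCOC(=O)C#C[C@@H]1COC(C)(C)O1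
F11 | step 22 | prop-2-en-1-yl (4R)-4,5-dihydroxypent-2-ynoate | C=CCOC(=O)C#C[C@@H](O)CO
F12 | step 22 | (2R)-2-hydroxy-5-oxo-5-(prop-2-en-1-yloxy)pent-3-ynoic acid | C=CCOC(=O)C#C[C@@H](O)C(=O)O
F13 | step 22 | 1-methyl 5-(prop-2-en-1-yl) (2R)-2-hydroxypent-3-ynedioate | C=CCOC(=O)C#C[C@@H](O)C(=O)OC
F14 | step 22 | alkynoate analogue of bromoacetal 28 (C11, C12 epimers) | C=C1CCCC(C)(C)[C@@H]2CC[C@@](C)(C(Br)C(OC)O[C@H](C#CC(=O)OCC=C)C(=O)OC)[C@H]12
F15 | step 22 | methyl (2R,4S)-5-methoxy-3-[2-oxo-2-(prop-2-en-1-yloxy)ethylidene]-4-[(1R,3aR,8aS)-1,4,4-trimethyl-8-methylidenedecahydroazulen-1-yl]oxolane-2-carboxylate (alkene and C5 isomers) | C=C1CCCC(C)(C)[C@@H]2CC[C@@](C)([C@@H]3C(OC)O[C@@H](C(=O)OC)C3=CC(=O)OCC=C)[C@H]12
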